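At the last reading, 52 min, the runs so far can be compared as fractions of their own charge, and the zeta run is asked at that same time.

| flask | starting material | free catalyst | time |
|---|---|---|---|
| alpha | 0.0500 M | 0.00400 M |  |
| gamma | 0.0250 M | 0.00400 M |  |
| epsilon | 0.150 M | 0.00400 M |  |
| beta | 0.0500 M | 0.00600 M |  |
| zeta | 0.0250 M | 0.00200 M | 52 min |

| alpha run: time / min | alpha run: [target] / M | gamma run: time / min | gamma run: [target] / M | epsilon run: time / min | epsilon run: [target] / M | beta run: time / min | beta run: [target] / M |
|---|---|---|---|---|---|---|---|
| 3.0 | 0.0010 | 3.0 | 0 | 3.0 | 0.0025 | 3.0 | 6 × 10⁻⁴ |
| 9.0 | 0.0052 | 9.0 | 0.0026 | 9.0 | 0.0143 | 9.0 | 0.0069 |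
| 17 | 0.0117 | 17 | 0.0059 | 17 | 0.0349 | 17 | 0.0150 |
| 27 | 0.0189 | 27 | 0.0086 | 27 | 0.0554 | 27 | 0.0247 |
| 39 | 0.0248 | 39 | 0.0115 | 39 | 0.0716 | 39 | 0.0322 |
| 52 | 0.0290 | 52 | 0.0142 | 52 | 0.0841 | 52 | 0.0369 |

(each reading ± 8 × 10⁻⁴ M)

- Overall: starting material -> target, with free catalyst as catalyst.
- Constant volume, constant temperature.
- An order is taken over about fifteen percent of the charge, up and down.

- apparent order in [free catalyst] of the starting rate, round the charge of the alpha run (the rate where two percent of its starting material have turned into target)
- apparent order in [starting material] of the starting rate, round the charge of the alpha run (the rate where two percent of its starting material have turned into target) (one fixed amount of target, the same in the runs compared)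
- the gamma run starts with 0.0250 M less of starting material than the alpha run, and with no target. Compared where both hold the same amount of starting material, once fifteen percent of what the gamma run was charged with has turned into target, is the gamma run faster, slower or alike (within a tenth)?
- target in the zeta run at 52 min, as a share of the starting material charged

For each run, take the share of the charge turned at that reading, and then the logarithm of charge over what is left, divided by the free catalyst charged.

| run | share turned | ln(charge/left) over free catalyst |
|---|---|---|
| alpha | 58.0% | 217 M⁻¹ |
| gamma | 56.8% | 210 M⁻¹ |
| epsilon | 56.1% | 206 M⁻¹ |
| beta | 73.8% | 223 M⁻¹ |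

The gamma run looks nearly like the alpha run: it has the same free catalyst and half the starting material. Their shares differ by 1.2 percentage points, which is less than the 3.20% scatter of one gamma reading taken as a share. So between these two runs, at this reading and with the free catalyst held fixed, the charge barely moves the share, as in a pseudo-first-order loss of starting material whose rate constant may change with time. The beta run has 1.50 times the free catalyst of the alpha run and 1.54 times its logarithm.

The last column therefore stays nearly level, and I carry its mean, 214 M⁻¹: the catalyst clock, meaning the logarithm of charge over left that each unit of free catalyst has produced by 52 min.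

The zeta run has the charge of the gamma run and half its free catalyst. Its logarithm is then 0.428, so I expect 34.8% turned. That is lower than the gamma run's 56.8%, at 0.613 of it.

The forecast gives 37% for the zeta run, higher than my figure, with orders of 0.7 in free catalyst and 0.9 in starting material. For the gamma run against the alpha run, at the same amount of starting material, its answer is faster: “Gamma is clearly faster, which points to product inhibition or catalyst loss.”

The zeta run gives 34.3%. The orders are 0.60 in free catalyst and 0.62 in starting material. Where both hold the same amount of starting material, the gamma run is faster, at 1.6 times the rate of the alpha run.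

    active catalyst + starting material → target + active catalyst (6.660 M⁻¹ min⁻¹)
    active catalyst → spent catalyst (0.01668 min⁻¹)
    free catalyst → active catalyst (0.1464 min⁻¹)

The 34.3% of the zeta run is a clock reading of 210 M⁻¹, beside the 214 M⁻¹ carried from the earlier runs. The loss of active catalyst to spent catalyst costs the zeta run 11 points: without that loss the zeta run stands at 45.2%, a clock reading of 301 M⁻¹.

(The earlier runs and the new flask stem from a simulated flask for substances that don't exist, noise included.)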